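**Retrosynthetic overview**
- The maleimide C=C is made last, by selenoxide elimination from a 3-acylsuccinimide. The acyl–ring bond comes from C-acylation of the dianion of (S)-octenylsuccinimide (fragment B) with the decalin acid (fragment A).
- In fragment A, C3=C4 comes from a C3 ketone (enol triflate, then formate reduction), and 8-H/8a-H come from an OH-directed hydrogenation of a C8=C8a alkene.
- Key disconnection: the C4–C4a bond, closed by intramolecular aldol addition of a methyl ketone enolate to a cyclohexenone carbonyl. This closes ring A and creates the 4a-OH.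
- The aldol substrate comes from a resorcinol-derived 1,3-dione (ring B) and a keto-enoate (asymmetric Michael addition), followed by triflation and Negishi methylation.
- Ring order: ring B (arene hydrogenation), then ring A (aldol); the succinimide ring (from maleic anhydride) is oxidised to the maleimide at the end.

Assumption: decalin locants follow the target (C1 bears the acyl carbon, C2 and C8 the methyls, C4a the oxygen, C6 the carboxyl). Compounds 7–24 are an about 1:1 pair of C6 epimers, drawn without configuration at C6, that converge in step 16. The sp3 ring carbons of the succinimide in 20–28 are drawn without configuration and become sp2 in step 17.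

**Step 1**
Reactants: 1 ethyl 3,5-dihydroxybenzoate
Product: 2 ethyl 3,5-dioxocyclohexane-1-carboxylate
Conditions: H2 (4 bar), Rh/Al2O3 (5 wt% Rh), NaOH (1.0 equiv), EtOH/H2O, 25 °C; then HCl to pH 3
Reagents that add atoms: none
Why: Partial catalytic hydrogenation of the resorcinol monoanion stops at the 1,3-dione because the vinylogous carboxylate formed resists further reduction; no stereocentre is fixed yet.

**Step 2**
Reactants: 3 butane-2,3-dione; 4 tert-butyl 2-(diethoxyphosphoryl)acetate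
Product: 5 tert-butyl (2E)-3-methyl-4-oxopent-2-enoate
Conditions: NaH, THF, 0 °C; then the diketone in threefold excess, −40 → 0 °C
Reagents that add atoms: none
Why: Horner–Wadsworth–Emmons mono-olefination of the symmetrical diketone (used in excess) gives the E enoate, with the ester trans to the acetyl group.

**Step 3**
Reactants: 2 ethyl 3,5-dioxocyclohexane-1-carboxylate; 5 tert-butyl (2E)-3-methyl-4-oxopent-2-enoate
Product: 7 tert-butyl (2S,3S)-2-[4-(ethoxycarbonyl)-6-oxo-2-(trifluoromethylsulfonyloxy)cyclohex-1-en-1-yl]-3-methyl-4-oxopentanoate, via Michael adduct 6 (not isolated)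
Conditions: 9-amino-9-deoxy-epi-quinidine or 9-amino-9-deoxy-epi-quinine (10 mol%; pseudo-enantiomer chosen for the (2S,3S)-adduct), CF3CO2H (20 mol%), CH2Cl2, 23 °C, 48 h; then i-Pr2NEt, Tf2O, −78 °C
Reagents that add atoms: trifluoromethanesulfonic anhydride, O=S(=O)(OS(=O)(=O)C(F)(F)F)C(F)(F)F
Why: Iminium-catalysed asymmetric Michael addition of the 1,3-dione to the enone carbon β to the ketone sets C1 by face selection on the chiral iminium ion (by analogy with warfarin-type additions; sense not established for this substrate); C2 settles trans to the ester in the cyclic hemiketal form of 6, and O-triflation of either dione oxygen then gives the vinylogous acyl triflate as the C6 epimer pair.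

**Step 4**
Reactants: 7 tert-butyl (2S,3S)-2-[4-(ethoxycarbonyl)-6-oxo-2-(trifluoromethylsulfonyloxy)cyclohex-1-en-1-yl]-3-methyl-4-oxopentanoate
Product: 8 tert-butyl (2S,3S)-2-[4-(ethoxycarbonyl)-2-methyl-6-oxocyclohex-1-en-1-yl]-3-methyl-4-oxopentanoate
Conditions: MeZnCl (1.5 equiv), Pd(PPh3)4 (5 mol%), THF, 0 → 23 °C
Reagents that add atoms: methylzinc chloride, C[Zn]Cl
Why: Negishi cross-coupling of the vinylogous acyl triflate installs the C8 methyl under neutral conditions that leave the ketone, both esters and the C1/C2 stereocentres untouched.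

**Step 5**
Reactants: 8 tert-butyl (2S,3S)-2-[4-(ethoxycarbonyl)-2-methyl-6-oxocyclohex-1-en-1-yl]-3-methyl-4-oxopentanoate
Product: 9 1-tert-butyl 6-ethyl (1S,2S,4aR)-4a-hydroxy-2,8-dimethyl-3-oxo-1,2,3,4,4a,5,6,7-octahydronaphthalene-1,6-dicarboxylate
Conditions: LiN(i-Pr)2 (1.15 equiv), THF, −78 °C, 30 min; AcOH, −78 °C
Reagents that add atoms: none
Why: Key step, an intramolecular aldol addition (6-exo) of the kinetic lithium enolate of the methyl ketone to the enone carbonyl that closes ring A; allylic 1,3-strain with the C8 methyl holds C1–H in the enone plane, so the chain reaches C4a from the face opposite the ester and the new 4a-OH ends up cis to the C1 ester, while the cold acidic quench prevents retro-aldol and dehydration.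

**Step 6**
Reactants: 9 1-tert-butyl 6-ethyl (1S,2S,4aR)-4a-hydroxy-2,8-dimethyl-3-oxo-1,2,3,4,4a,5,6,7-octahydronaphthalene-1,6-dicarboxylate
Product: 10 1-tert-butyl 6-ethyl (1R,2S,4aR,8S,8aR)-4a-hydroxy-2,8-dimethyl-3-oxodecahydronaphthalene-1,6-dicarboxylate
Conditions: H2 (10 bar), [Ir(cod)(PCy3)(py)]PF6 (10 mol%), CH2Cl2, 23 °C
Reagents that add atoms: none
Why: Hydroxyl-directed hydrogenation delivers both hydrogens to the tetrasubstituted C8=C8a bond from the face of the allylic 4a-OH, setting 8a-H and 8-H cis to the hydroxyl (cis-fused decalin, C8 methyl on the other face).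

**Step 7**
Reactants: 10 1-tert-butyl 6-ethyl (1R,2S,4aR,8S,8aR)-4a-hydroxy-2,8-dimethyl-3-oxodecahydronaphthalene-1,6-dicarboxylate
Product: 12 (1R,2S,4aR,8S,8aR)-6-(ethoxycarbonyl)-2,8-dimethyl-3-oxo-4a-(trimethylsilyloxy)decahydronaphthalene-1-carboxylic acid, via bis-silyl compound 11 (not isolated)
Conditions: Me3SiOTf (3.0 equiv), 2,6-lutidine (4.0 equiv), CH2Cl2, −78 → 23 °C; then pH 7 phosphate buffer, THF, 0 °C
Reagents that add atoms: trimethylsilyl trifluoromethanesulfonate, C[Si](C)(C)OS(=O)(=O)C(F)(F)F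
Why: The silyl triflate silylates the tertiary alcohol and converts the tert-butyl ester into the silyl ester with loss of isobutene; the buffered work-up hydrolyses the silyl ester to the acid while the tertiary silyl ether stays.

**Step 8**
Reactants: 12 (1R,2S,4aR,8S,8aR)-6-(ethoxycarbonyl)-2,8-dimethyl-3-oxo-4a-(trimethylsilyloxy)decahydronaphthalene-1-carboxylic acid
Product: 13 (1S,2S,4aS,8S,8aR)-6-(ethoxycarbonyl)-2,8-dimethyl-3-(trifluoromethylsulfonyloxy)-4a-(trimethylsilyloxy)-1,2,4a,5,6,7,8,8a-octahydronaphthalene-1-carboxylic acid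
Conditions: KN(SiMe3)2 (2.2 equiv), THF, −78 °C; PhNTf2 (1.1 equiv), −78 → −30 °C; aq. NH4Cl
Reagents that add atoms: N-phenylbis(trifluoromethanesulfonimide), O=S(=O)(N(c1ccccc1)S(=O)(=O)C(F)(F)F)C(F)(F)F
Why: Kinetic enolate triflation: the hindered amide base deprotonates the C4 methylene rather than the C2 methine next to the carboxylate-bearing C1, and the triflimide traps the enolate as the C3–C4 enol triflate without touching C2.

**Step 9**
Reactants: 13 (1S,2S,4aS,8S,8aR)-6-(ethoxycarbonyl)-2,8-dimethyl-3-(trifluoromethylsulfonyloxy)-4a-(trimethylsilyloxy)-1,2,4a,5,6,7,8,8a-octahydronaphthalene-1-carboxylic acid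
Product: 14 (1S,2R,4aR,8S,8aR)-6-(ethoxycarbonyl)-2,8-dimethyl-4a-(trimethylsilyloxy)-1,2,4a,5,6,7,8,8a-octahydronaphthalene-1-carboxylic acid
Conditions: Pd(OAc)2 (5 mol%), PPh3 (10 mol%), n-Bu3N, HCO2H, DMF, 60 °C
Reagents that add atoms: none
Why: Palladium-catalysed formate reduction of the enol triflate (hydride transfer to the vinylpalladium intermediate) gives the C3=C4 alkene with the double bond fixed in position.

**Step 10**
Reactants: 15 maleic anhydride; 16 4-methoxybenzylamine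
Product: 17 (2Z)-4-[(4-methoxybenzyl)amino]-4-oxobut-2-enoic acid
Conditions: Et2O, 0 → 23 °C
Reagents that add atoms: none
Why: Ring-opening acylation of the amine by the cyclic anhydride gives the maleamic acid.

**Step 11**
Reactants: 17 (2Z)-4-[(4-methoxybenzyl)amino]-4-oxobut-2-enoic acid
Product: 18 1-(4-methoxybenzyl)-1H-pyrrole-2,5-dione
Conditions: Ac2O, NaOAc (0.3 equiv), 80 °C
Reagents that add atoms: none
Why: Cyclodehydration of the maleamic acid through its mixed anhydride closes the maleimide ring.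

**Step 12**
Reactants: 18 1-(4-methoxybenzyl)-1H-pyrrole-2,5-dione; 19 heptanal
Product: 20 (2R)-2-[1-(4-methoxybenzyl)-2,5-dioxopyrrolidin-3-yl]heptanal
Conditions: (S)-2-[diphenyl(trimethylsilyloxy)methyl]pyrrolidine (10 mol%), CHCl3, 23 °C, 24 h; the aldehyde in slight excess
Reagents that add atoms: none
Why: Enamine-catalysed Michael addition, a pure addition of the aldehyde α-carbon across the maleimide C=C: the E enamine of heptanal is attacked on the face away from the diphenyl(silyloxy)methyl group, which sets the side-chain stereocentre (R in the aldehyde, S once the formyl group is a vinyl group).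

**Step 13**
Reactants: 20 (2R)-2-[1-(4-methoxybenzyl)-2,5-dioxopyrrolidin-3-yl]heptanal
Product: 21 1-(4-methoxybenzyl)-3-[(3S)-oct-1-en-3-yl]pyrrolidine-2,5-dione
Conditions: Zn, CH2Br2, TiCl4, THF/CH2Cl2, 0 → 23 °C
Reagents that add atoms: dibromomethane, BrCBr
Why: Takai–Lombardo methylenation with the non-basic zinc/titanium methylene reagent turns the aldehyde into the vinyl group without epimerising the α-stereocentre or attacking the imide.

**Step 14**
Reactants: 21 1-(4-methoxybenzyl)-3-[(3S)-oct-1-en-3-yl]pyrrolidine-2,5-dione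
Product: 22 3-[(3S)-oct-1-en-3-yl]pyrrolidine-2,5-dione
Conditions: (NH4)2Ce(NO3)6 (3 equiv), MeCN/H2O 3:1, 0 → 23 °C
Reagents that add atoms: none
Why: Oxidative N-debenzylation: single-electron oxidation of the electron-rich 4-methoxybenzyl group and hydrolysis of the resulting iminium ion free the imide N–H.

**Step 15**
Reactants: 14 (1S,2R,4aR,8S,8aR)-6-(ethoxycarbonyl)-2,8-dimethyl-4a-(trimethylsilyloxy)-1,2,4a,5,6,7,8,8a-octahydronaphthalene-1-carboxylic acid; 22 3-[(3S)-oct-1-en-3-yl]pyrrolidine-2,5-dione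
Product: 24 ethyl (1S,2R,4aR,8S,8aR)-2,8-dimethyl-1-({4-[(3S)-oct-1-en-3-yl]-2,5-dioxopyrrolidin-3-yl}carbonyl)-4a-(trimethylsilyloxy)-1,2,4a,5,6,7,8,8a-octahydronaphthalene-6-carboxylate, via acyl imidazolide 23 (not isolated)
Conditions: the acid, 1,1′-carbonyldiimidazole, THF, 23 °C; added to the dianion of the imide (imide in 2.5-fold excess, LiN(i-Pr)2, two equivalents per imide), THF, −78 → −20 °C; aq. NH4Cl
Reagents that add atoms: none
Why: Crossed Claisen-type C-acylation: the N,C-dianion of the imide (C-deprotonation at the unsubstituted CH2) attacks the acyl imidazolide and joins the two fragments, and the cold conditions keep the C6 ethyl ester and the C1 stereocentre intact.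

**Step 16**
Reactants: 24 ethyl (1S,2R,4aR,8S,8aR)-2,8-dimethyl-1-({4-[(3S)-oct-1-en-3-yl]-2,5-dioxopyrrolidin-3-yl}carbonyl)-4a-(trimethylsilyloxy)-1,2,4a,5,6,7,8,8a-octahydronaphthalene-6-carboxylate
Product: 26 (1S,2R,4aR,6R,8S,8aR)-4a-hydroxy-2,8-dimethyl-1-({4-[(3S)-oct-1-en-3-yl]-2,5-dioxopyrrolidin-3-yl}carbonyl)-1,2,4a,5,6,7,8,8a-octahydronaphthalene-6-carboxylic acid, via C6-equilibrated ethyl ester 25 (not isolated)
Conditions: NaOEt (6 equiv), EtOH, 60 °C; then NaOH, H2O, 23 °C; then HCl to pH 3; chromatography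
Reagents that add atoms: sodium hydroxide, [Na+].[OH-]
Why: Base-mediated ester epimerisation brings C6 to the equatorial (6R) epimer, in which the ester is cis to the C8 methyl and avoids the syn-diaxial clash with the 4a oxygen, while the β-keto imide is protected as its enolate and the silyl ether is cleaved by ethoxide; saponification then frees the acid and the minor 6S acid is removed by chromatography.

**Step 17**
Reactants: 26 (1S,2R,4aR,6R,8S,8aR)-4a-hydroxy-2,8-dimethyl-1-({4-[(3S)-oct-1-en-3-yl]-2,5-dioxopyrrolidin-3-yl}carbonyl)-1,2,4a,5,6,7,8,8a-octahydronaphthalene-6-carboxylic acid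
Product: 29 (1S,2R,4aR,6R,8S,8aR)-4a-hydroxy-2,8-dimethyl-1-({4-[(3S)-oct-1-en-3-yl]-2,5-dioxo-2,5-dihydro-1H-pyrrol-3-yl}carbonyl)-1,2,4a,5,6,7,8,8a-octahydronaphthalene-6-carboxylic acid, via selenide 27 (not isolated), via selenoxide 28 (not isolated)
Conditions: PhSeCl (1.2 equiv), pyridine, CH2Cl2, 0 °C; then H2O2 (30% aq.), 0 → 23 °C
Reagents that add atoms: none
Why: α-Selenenylation of the β-keto imide at its doubly activated carbon, then oxidation and selenoxide syn-elimination with the only β-hydrogen (the succinimide C–H next to the side chain), gives the maleimide under neutral conditions that spare the stereocentre adjacent to the new double bond.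

**Compound list**
1 | ethyl 3,5-dihydroxybenzoate | CCOC(=O)c1cc(O)cc(O)c1 | starting material
2 | ethyl 3,5-dioxocyclohexane-1-carboxylate | CCOC(=O)C1CC(=O)CC(=O)C1 | intermediate
3 | butane-2,3-dione | CC(=O)C(C)=O | starting material
4 | tert-butyl 2-(diethoxyphosphoryl)acetate | CCOP(=O)(CC(=O)OC(C)(C)C)OCC | starting material
5 | tert-butyl (2E)-3-methyl-4-oxopent-2-enoate | CC(=O)/C(C)=C/C(=O)OC(C)(C)C | intermediate
6 | tert-butyl (2S,3S)-2-[4-(ethoxycarbonyl)-2,6-dioxocyclohexyl]-3-methyl-4-oxopentanoate (open form of the cyclic hemiketal) | CC(C)(C)OC(=O)[C@H](C1C(=O)CC(C(=O)OCC)CC1=O)[C@H](C)C(C)=O | intermediate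
7 | tert-butyl (2S,3S)-2-[4-(ethoxycarbonyl)-6-oxo-2-(trifluoromethylsulfonyloxy)cyclohex-1-en-1-yl]-3-methyl-4-oxopentanoate | CC(C)(C)OC(=O)[C@H](C1=C(OS(=O)(=O)C(F)(F)F)CC(C(=O)OCC)CC1=O)[C@H](C)C(C)=O | intermediate
8 | tert-butyl (2S,3S)-2-[4-(ethoxycarbonyl)-2-methyl-6-oxocyclohex-1-en-1-yl]-3-methyl-4-oxopentanoate | CC(C)(C)OC(=O)[C@H](C1=C(C)CC(C(=O)OCC)CC1=O)[C@H](C)C(C)=O | intermediate
9 | 1-tert-butyl 6-ethyl (1S,2S,4aR)-4a-hydroxy-2,8-dimethyl-3-oxo-1,2,3,4,4a,5,6,7-octahydronaphthalene-1,6-dicarboxylate (OH cis to the C1 ester, 2-Me trans to it) | CC(C)(C)OC(=O)[C@@H]1C2=C(C)CC(C(=O)OCC)C[C@@]2(O)CC(=O)[C@H]1C | intermediate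
10 | 1-tert-butyl 6-ethyl (1R,2S,4aR,8S,8aR)-4a-hydroxy-2,8-dimethyl-3-oxodecahydronaphthalene-1,6-dicarboxylate (cis-fused; 8-H and 8a-H cis to OH) | CC(C)(C)OC(=O)[C@@H]1[C@H]2[C@@H](C)CC(C(=O)OCC)C[C@@]2(O)CC(=O)[C@H]1C | intermediate
11 | 6-ethyl 1-trimethylsilyl (1R,2S,4aR,8S,8aR)-2,8-dimethyl-3-oxo-4a-(trimethylsilyloxy)decahydronaphthalene-1,6-dicarboxylate | C[Si](C)(C)OC(=O)[C@@H]1[C@H]2[C@@H](C)CC(C(=O)OCC)C[C@@]2(O[Si](C)(C)C)CC(=O)[C@H]1C | intermediate
12 | (1R,2S,4aR,8S,8aR)-6-(ethoxycarbonyl)-2,8-dimethyl-3-oxo-4a-(trimethylsilyloxy)decahydronaphthalene-1-carboxylic acid | OC(=O)[C@@H]1[C@H]2[C@@H](C)CC(C(=O)OCC)C[C@@]2(O[Si](C)(C)C)CC(=O)[C@H]1C | intermediate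
13 | (1S,2S,4aS,8S,8aR)-6-(ethoxycarbonyl)-2,8-dimethyl-3-(trifluoromethylsulfonyloxy)-4a-(trimethylsilyloxy)-1,2,4a,5,6,7,8,8a-octahydronaphthalene-1-carboxylic acid | OC(=O)[C@@H]1[C@H]2[C@@H](C)CC(C(=O)OCC)C[C@@]2(O[Si](C)(C)C)C=C(OS(=O)(=O)C(F)(F)F)[C@H]1C | intermediate
14 | (1S,2R,4aR,8S,8aR)-6-(ethoxycarbonyl)-2,8-dimethyl-4a-(trimethylsilyloxy)-1,2,4a,5,6,7,8,8a-octahydronaphthalene-1-carboxylic acid | OC(=O)[C@@H]1[C@H]2[C@@H](C)CC(C(=O)OCC)C[C@@]2(O[Si](C)(C)C)C=C[C@H]1C | intermediate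
15 | maleic anhydride | O=C1OC(=O)C=C1 | starting material
16 | 4-methoxybenzylamine | COc1ccc(CN)cc1 | starting material
17 | (2Z)-4-[(4-methoxybenzyl)amino]-4-oxobut-2-enoic acid | COc1ccc(CNC(=O)/C=C\C(=O)O)cc1 | intermediate
18 | 1-(4-methoxybenzyl)-1H-pyrrole-2,5-dione | COc1ccc(CN2C(=O)C=CC2=O)cc1 | intermediate
19 | heptanal | CCCCCCC=O | starting material
20 | (2R)-2-[1-(4-methoxybenzyl)-2,5-dioxopyrrolidin-3-yl]heptanal | O=C[C@H](CCCCC)C1CC(=O)N(Cc2ccc(OC)cc2)C1=O | intermediate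
21 | 1-(4-methoxybenzyl)-3-[(3S)-oct-1-en-3-yl]pyrrolidine-2,5-dione | C=C[C@H](CCCCC)C1CC(=O)N(Cc2ccc(OC)cc2)C1=O | intermediate
22 | 3-[(3S)-oct-1-en-3-yl]pyrrolidine-2,5-dione | C=C[C@H](CCCCC)C1CC(=O)NC1=O | intermediate
23 | ethyl (1S,2R,4aR,8S,8aR)-1-(1H-imidazol-1-ylcarbonyl)-2,8-dimethyl-4a-(trimethylsilyloxy)-1,2,4a,5,6,7,8,8a-octahydronaphthalene-6-carboxylate | O=C(n1ccnc1)[C@@H]1[C@H]2[C@@H](C)CC(C(=O)OCC)C[C@@]2(O[Si](C)(C)C)C=C[C@H]1C | intermediate
24 | ethyl (1S,2R,4aR,8S,8aR)-2,8-dimethyl-1-({4-[(3S)-oct-1-en-3-yl]-2,5-dioxopyrrolidin-3-yl}carbonyl)-4a-(trimethylsilyloxy)-1,2,4a,5,6,7,8,8a-octahydronaphthalene-6-carboxylate | C=C[C@H](CCCCC)C1C(C(=O)[C@@H]2[C@H]3[C@@H](C)CC(C(=O)OCC)C[C@@]3(O[Si](C)(C)C)C=C[C@H]2C)C(=O)NC1=O | intermediate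
25 | ethyl (1S,2R,4aR,6R,8S,8aR)-4a-hydroxy-2,8-dimethyl-1-({4-[(3S)-oct-1-en-3-yl]-2,5-dioxopyrrolidin-3-yl}carbonyl)-1,2,4a,5,6,7,8,8a-octahydronaphthalene-6-carboxylate | C=C[C@H](CCCCC)C1C(C(=O)[C@@H]2[C@H]3[C@@H](C)C[C@@H](C(=O)OCC)C[C@@]3(O)C=C[C@H]2C)C(=O)NC1=O | intermediate
26 | (1S,2R,4aR,6R,8S,8aR)-4a-hydroxy-2,8-dimethyl-1-({4-[(3S)-oct-1-en-3-yl]-2,5-dioxopyrrolidin-3-yl}carbonyl)-1,2,4a,5,6,7,8,8a-octahydronaphthalene-6-carboxylic acid | C=C[C@H](CCCCC)C1C(C(=O)[C@@H]2[C@H]3[C@@H](C)C[C@@H](C(=O)O)C[C@@]3(O)C=C[C@H]2C)C(=O)NC1=O | intermediate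
27 | 3-(phenylselanyl) derivative of 26 (PhSe on the succinimide carbon that bears the acyl group, trans to the octenyl group) | C=C[C@H](CCCCC)C1C(=O)NC(=O)C1([Se]c3ccccc3)C(=O)[C@@H]4[C@H]5[C@@H](C)C[C@@H](C(=O)O)C[C@@]5(O)C=C[C@H]4C | intermediate
28 | selenoxide of 27 | C=C[C@H](CCCCC)C1C(=O)NC(=O)C1([Se](=O)c3ccccc3)C(=O)[C@@H]4[C@H]5[C@@H](C)C[C@@H](C(=O)O)C[C@@]5(O)C=C[C@H]4C | intermediate
29 | (1S,2R,4aR,6R,8S,8aR)-4a-hydroxy-2,8-dimethyl-1-({4-[(3S)-oct-1-en-3-yl]-2,5-dioxo-2,5-dihydro-1H-pyrrol-3-yl}carbonyl)-1,2,4a,5,6,7,8,8a-octahydronaphthalene-6-carboxylic acid | C=C[C@H](CCCCC)C1=C(C(=O)[C@@H]2[C@H]3[C@@H](C)C[C@@H](C(=O)O)C[C@@]3(O)C=C[C@H]2C)C(=O)NC1=O | target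

**Step count**
- Total: 17 steps.
- Longest linear sequence: 11 steps (step 1 or step 2, then steps 3–9 and 15–17). The succinimide branch is steps 10–14.

**Three steps most likely to fail**

Step 3 (the sense and level of induction at C1, and the C2 ratio, are not established for this trisubstituted keto-enoate). The fallback sets out from 2 and comes back at 6. Compound 2 is condensed (Knoevenagel, piperidinium acetate) with tert-butyl glyoxylate F1, itself made by NaIO4 cleavage of di-tert-butyl L-tartrate. The product is the alkylidene dione F2. An inverse-electron-demand hetero-Diels–Alder reaction of F2 with (E)-2-methoxybut-2-ene, catalysed by Cu(OTf)2 and 2,2′-isopropylidenebis(4-tert-butyl-2-oxazoline) (used as whichever enantiomer leads to (2S,3S)-6), gives the dihydropyran ketal F3; the endo-alkoxy transition state fixes the 1,2-trans relationship stereospecifically. Dilute HCl in THF opens F3 to 6, which is triflated as in the second stage of step 3.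

Step 5 (enolate regiochemistry, 1,2- against 1,4-addition, and loss of water from the ketol). The fallback sets out from 8 and comes back at 9. Compound 8 is converted with LiN(i-Pr)2 and Me3SiCl (in situ quench, −78 °C) into the kinetic silyl enol ether F4 of the methyl ketone. Ring A is then closed by an intramolecular Mukaiyama aldol addition (TiCl4, CH2Cl2, −78 °C, aqueous work-up) to give 9.

Step 15 (C-acylation of the imide dianion by a hindered acyl donor). The fallback sets out from 14 through 23 and comes back at 24. The acyl imidazolide 23 is reduced with NaBH4 (THF/H2O, 0 °C) to the primary alcohol F5, which is oxidised with Dess–Martin periodinane to the aldehyde F6. The dianion of 22 adds to F6 at −78 °C (aldol addition) to give the β-hydroxy imide F7, and a second Dess–Martin oxidation gives 24.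

**Further compounds**
F1 | step 3 | tert-butyl 2-oxoacetate | CC(C)(C)OC(=O)C=O
F2 | step 3 | tert-butyl 2-[4-(ethoxycarbonyl)-2,6-dioxocyclohexylidene]acetate | CC(C)(C)OC(=O)C=C1C(=O)CC(C(=O)OCC)CC1=O
F3 | step 3 | tert-butyl 7-(ethoxycarbonyl)-2-methoxy-2,3-dimethyl-5-oxo-3,4,5,6,7,8-hexahydro-2H-chromene-4-carboxylate (3,4-trans, configured as C2 and C1 of 6) | CC(C)(C)OC(=O)[C@H]1[C@H](C)C(C)(OC)OC2=C1C(=O)CC(C(=O)OCC)C2
F4 | step 5 | tert-butyl (2S,3S)-2-[4-(ethoxycarbonyl)-2-methyl-6-oxocyclohex-1-en-1-yl]-3-methyl-4-(trimethylsilyloxy)pent-4-enoate | CC(C)(C)OC(=O)[C@H](C1=C(C)CC(C(=O)OCC)CC1=O)[C@H](C)C(=C)O[Si](C)(C)C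
F5 | step 15 | ethyl (1S,2R,4aR,8S,8aR)-1-(hydroxymethyl)-2,8-dimethyl-4a-(trimethylsilyloxy)-1,2,4a,5,6,7,8,8a-octahydronaphthalene-6-carboxylate | OC[C@@H]1[C@H]2[C@@H](C)CC(C(=O)OCC)C[C@@]2(O[Si](C)(C)C)C=C[C@H]1C
F6 | step 15 | ethyl (1S,2R,4aR,8S,8aR)-1-formyl-2,8-dimethyl-4a-(trimethylsilyloxy)-1,2,4a,5,6,7,8,8a-octahydronaphthalene-6-carboxylate | O=C[C@@H]1[C@H]2[C@@H](C)CC(C(=O)OCC)C[C@@]2(O[Si](C)(C)C)C=C[C@H]1C
F7 | step 15 | ethyl (1S,2R,4aR,8S,8aR)-1-(hydroxy{4-[(3S)-oct-1-en-3-yl]-2,5-dioxopyrrolidin-3-yl}methyl)-2,8-dimethyl-4a-(trimethylsilyloxy)-1,2,4a,5,6,7,8,8a-octahydronaphthalene-6-carboxylate | C=C[C@H](CCCCC)C1C(C(O)[C@@H]2[C@H]3[C@@H](C)CC(C(=O)OCC)C[C@@]3(O[Si](C)(C)C)C=C[C@H]2C)C(=O)NC1=O
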